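**Plan**

1. Locants (furo[3,4-c]furan): C1(aryl)–O2–C3H2–C3a(OH)–C4(aryl)–O5–C6H2–C6a(H); the oxolane holding C1/O2/C3 is ring B, the one holding C4/O5/C6 is ring A. Retrosynthesis cuts O5–C6 first (ring A), then C3–C3a and O2–C1 together (ring B → formaldehyde + a cyclopropane whose ring bond joins the future C3a and C1), then the cyclopropane → Z-2-silyloxy enone + aryl carbene, and the enone → 1,2-diketone → aryl alkyne.
2. Forward order: aryl alkyne → diketone → enone → cyclopropane → ring B by insertion of CH2=O into the cyclopropane bond → reduction of the C4 ketone → ring A by SN2 at C6 (last ring) → desilylation.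
3. Enabling feature: the future C1 carries the 3,4-dimethoxyphenyl group (benzylic cation donor) and the future C3a carries the aroyl C=O (the future C4) next to its oxygen. The cyclopropane bond between them is therefore the only donor–acceptor bond and opens as a 1,3-zwitterion exactly where CH2–O must enter.
4. Stereochemistry: C6a from the chiral-sulfide ylide cyclopropanation; C3a from A1,3 strain in the ring-B closure; C1 from the aryl/CH2OSi anti preference (convergent through the benzylic cation); C4 from Felkin–Anh reduction. The trans fusion follows from the fixed C3a/C6a pair and is locked by the irreversible SN2 closure of ring A.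

Key step: step 6

Remark 1: the SMILES encodes a trans-fused 3,7-dioxabicyclo[3.3.0]octane (3a-OH and 6a-H anti, each aryl syn to the OH or H on its neighbouring bridgehead), not the cis-fused natural gmelinol/paulownin series; the route is built for this strained isomer.
Remark 2: the sense of induction of the chiral sulfide in step 5 is assumed; if it proves opposite, the antipodal sulfide is used.

**Route**

Step 1
Reactants: 1 4-iodo-1,2-dimethoxybenzene; 2 tert-butyl(but-3-yn-1-yloxy)dimethylsilane
Product: 3 tert-butyl{[4-(3,4-dimethoxyphenyl)but-3-yn-1-yl]oxy}dimethylsilane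
Conditions: PdCl2(PPh3)2 (2 mol%), CuI (4 mol%), Et3N, THF, rt
Reagents that add atoms: none
Why: Sonogashira coupling; oxidative addition into the aryl iodide is easy even for the electron-rich ring, the copper acetylide of 2 transfers without touching the silyl ether, and no stereocenter is formed.

Step 2
Reactants: 3
Product: 4 4-{[tert-butyl(dimethyl)silyl]oxy}-1-(3,4-dimethoxyphenyl)butane-1,2-dione
Conditions: KMnO4, NaHCO3, MgSO4, acetone/H2O, 0 °C to rt
Reagents that add atoms: potassium permanganate, [K+].[O-][Mn](=O)(=O)=O
Why: Permanganate oxidation of an internal alkyne to the 1,2-diketone through the cyclic manganate ester; the bicarbonate/MgSO4 buffer should keep the medium neutral so that the TBS ether survives and C–C cleavage is suppressed.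

Step 3
Reactants: 4
Product: 5 (Z)-4-{[tert-butyl(dimethyl)silyl]oxy}-1-(3,4-dimethoxyphenyl)-2-{[tri(propan-2-yl)silyl]oxy}but-2-en-1-one
Conditions: i-Pr3SiOTf, Et3N, CH2Cl2, −78 to 0 °C
Reagents that add atoms: triisopropylsilyl trifluoromethanesulfonate, CC(C)[Si](OS(=O)(=O)C(F)(F)F)(C(C)C)C(C)C
Why: Soft enolisation and O-silylation of a diketone that can enolise only towards C3; the Z isomer (silyloxy cis to CH2OTBS) is expected for A1,3 reasons, and the geometry is not critical because the configuration of the silyloxy carbon is erased in step 6.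

Step 4
Reactants: 6 3,4-dimethoxybenzaldehyde
Product: 8 sodium salt of N'-(3,4-dimethoxybenzylidene)-4-methylbenzenesulfonohydrazide, via tosylhydrazone 7 (not isolated)
Conditions: TsNHNH2, MeOH, rt; then NaOMe (1.0 equiv), MeOH, rt; evaporate, dry in vacuo
Reagents that add atoms: p-toluenesulfonohydrazide, Cc1ccc(S(=O)(=O)NN)cc1; sodium methoxide, [Na+].[O-]C
Why: Condensation of the aldehyde with the sulfonyl hydrazide and deprotonation should give the Bamford–Stevens precursor as a storable salt; no stereocenter is involved.

Step 5
Reactants: 5; 8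
Product: 10 (3,4-dimethoxyphenyl)[(1R,2R,3R)-2-({[tert-butyl(dimethyl)silyl]oxy}methyl)-3-(3,4-dimethoxyphenyl)-1-{[tri(propan-2-yl)silyl]oxy}cyclopropyl]methanone, via aryldiazomethane 9 (not isolated)
Conditions: Rh2(OAc)4 (1 mol%), (1S,4S,5S)-isothiocineole [(1S,4S,5S)-4,7,7-trimethyl-6-thiabicyclo[3.2.1]octane] (20 mol%), BnEt3NCl (10 mol%), 1,4-dioxane, 40 °C; major diastereomer separated by chromatography
Reagents that add atoms: none
Why: Sulfur-ylide (Corey–Chaykovsky type) cyclopropanation in which 8 loses sulfinate to give 9, Rh2(OAc)4 passes the carbene to the chiral sulfide, and the benzylic sulfonium ylide adds to the enone β-carbon and closes by 3-exo-tet displacement of the sulfide; the sulfide-bound ylide selects the enone face and so sets cyclopropane C2 (the future C6a), the aryl group should end anti to CH2OTBS, and only the C2 configuration has to survive later.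

Step 6
Reactants: 10; 11 formaldehyde
Product: 12 (3,4-dimethoxyphenyl)[(3S,4S,5R)-4-({[tert-butyl(dimethyl)silyl]oxy}methyl)-5-(3,4-dimethoxyphenyl)-3-{[tri(propan-2-yl)silyl]oxy}oxolan-3-yl]methanone
Conditions: 11 (about 5 equiv, gaseous monomer from cracking dry paraformaldehyde, passed into the cold solution), Sn(OTf)2 (10 mol%), 4 Å molecular sieves, CH2Cl2, −45 to 0 °C
Reagents that add atoms: none
Why: Proposed new method: Sn(OTf)2 binds the aroyl oxygen of 10 and polarises the one cyclopropane bond (C1–C3) that joins the aryl-bearing benzylic carbon (donor) to the silyloxy/aroyl-bearing carbon (acceptor); the formaldehyde oxygen attacks the benzylic carbon as that bond breaks, giving a tin enolate tethered to an O-alkylated formaldehyde oxocarbenium ion, and the enolate carbon then adds to the CH2 carbon, so that CH2–O is inserted into the ring bond in one operation. The closest known reaction type is the Lewis-acid-catalysed formal [3+2] cycloaddition of aryl-substituted cyclopropane-1,1-diesters with aldehydes to give oxolanes; new here are the single ketone acceptor with a geminal silyloxy group and formaldehyde as the carbonyl partner. Ring B closes by a 5-(enolexo)-endo-trig aldol/Prins-type addition to the oxocarbenium ion, the mode that operates in the diester series. Oxolane C3 (quaternary) should be set by A1,3 strain in that closure: the allylic C4–H eclipses the enolate C=C, the oxocarbenium-bearing chain lies on one face and CH2OTBS on the other, so the aroyl group ends anti and the silyloxy group syn to CH2OTBS. C5 should be set by the preference of the aryl group to be anti to CH2OTBS, with either benzylic configuration of the cyclopropane converging because the electron-rich benzylic C–O bond ionises reversibly under the Lewis acid, and C4 is carried over untouched from cyclopropane C2. The step needs regioselective cleavage of the C1–C3 bond, secured by the vicinal 3,4-dimethoxyphenyl donor and aroyl acceptor, and chemoselection against Cloke–Wilson closure through the enolate oxygen, which is reversible for this benzylic ether and should drain to the C–C bonded product.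

Step 7
Reactants: 12
Product: 13 (R)-(3,4-dimethoxyphenyl)[(3S,4S,5R)-4-({[tert-butyl(dimethyl)silyl]oxy}methyl)-5-(3,4-dimethoxyphenyl)-3-{[tri(propan-2-yl)silyl]oxy}oxolan-3-yl]methanol
Conditions: LiBH(s-Bu)3, THF, −78 °C; H2O quench at −78 °C
Reagents that add atoms: none
Why: Felkin–Anh (non-chelation) reduction: the bulky, non-chelating OTIPS group on the quaternary α-carbon stands anti to the incoming hydride, which passes the ring CH2 (small) and not the substituted ring CH (medium), and this should give the (R)-carbinol whose aryl group will be syn to the C3a oxygen in ring A.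

Step 8
Reactants: 13
Product: 14 (R)-(3,4-dimethoxyphenyl)[(3S,4S,5R)-5-(3,4-dimethoxyphenyl)-4-(hydroxymethyl)-3-{[tri(propan-2-yl)silyl]oxy}oxolan-3-yl]methanol
Conditions: HF·pyridine, pyridine, THF, 0 °C
Reagents that add atoms: none
Why: Selective fluoride cleavage of the primary TBS ether; the tertiary TIPS ether is far more hindered and should stay, and the buffered reagent should not ionise the benzylic alcohol or ether.

Step 9
Reactants: 14
Product: 16 (1R,3aS,4R,6aS)-1,4-bis(3,4-dimethoxyphenyl)-3a-{[tri(propan-2-yl)silyl]oxy}tetrahydro-1H,3H-furo[3,4-c]furan (trans-fused), via primary tosylate 15 (not isolated)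
Conditions: n-BuLi (1.0 equiv), THF, −78 °C; TsCl (1.0 equiv), −78 to 0 °C; n-BuLi (1.05 equiv), 0 to 45 °C
Reagents that add atoms: p-toluenesulfonyl chloride, Cc1ccc(S(=O)(=O)Cl)cc1 (its tosyl group is in 15 only and is lost on closure)
Why: One-pot monotosylation and intramolecular Williamson etherification: the less hindered primary lithium alkoxide is sulfonylated and the benzylic alkoxide then closes ring A by irreversible 5-exo-tet SN2 at CH2 with retention at the carbinol carbon; with the tertiary oxygen blocked by the non-migrating TIPS group (no oxetane), the strained trans fusion is the only intramolecular outcome because C3a and C6a are already fixed.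

Step 10
Reactants: 16
Product: 17 (1R,3aS,4R,6aS)-1,4-bis(3,4-dimethoxyphenyl)tetrahydro-1H,3H-furo[3,4-c]furan-3a(4H)-ol (trans-fused; the target)
Conditions: Bu4NF, THF, 50 °C
Reagents that add atoms: none
Why: Fluoride desilylation of the tertiary silyl ether under non-acidic conditions, which should not ionise the strained benzylic C–O bonds; no stereocenter is touched.

**Compound list**

1 | 4-iodo-1,2-dimethoxybenzene | COc1ccc(I)cc1OC | starting material
2 | tert-butyl(but-3-yn-1-yloxy)dimethylsilane | C#CCCO[Si](C)(C)C(C)(C)C | starting material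
3 | tert-butyl{[4-(3,4-dimethoxyphenyl)but-3-yn-1-yl]oxy}dimethylsilane | COc1ccc(C#CCCO[Si](C)(C)C(C)(C)C)cc1OC | intermediate
4 | 4-{[tert-butyl(dimethyl)silyl]oxy}-1-(3,4-dimethoxyphenyl)butane-1,2-dione | COc1ccc(C(=O)C(=O)CCO[Si](C)(C)C(C)(C)C)cc1OC | intermediate
5 | (Z)-4-{[tert-butyl(dimethyl)silyl]oxy}-1-(3,4-dimethoxyphenyl)-2-{[tri(propan-2-yl)silyl]oxy}but-2-en-1-one | COc1ccc(C(=O)/C(O[Si](C(C)C)(C(C)C)C(C)C)=C/CO[Si](C)(C)C(C)(C)C)cc1OC | intermediate
6 | 3,4-dimethoxybenzaldehyde | COc1ccc(C=O)cc1OC | starting material
7 | (E)-N'-(3,4-dimethoxybenzylidene)-4-methylbenzenesulfonohydrazide | COc1ccc(/C=N/NS(=O)(=O)c2ccc(C)cc2)cc1OC | intermediate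
8 | sodium salt of N'-(3,4-dimethoxybenzylidene)-4-methylbenzenesulfonohydrazide | COc1ccc(/C=N/[N-]S(=O)(=O)c2ccc(C)cc2)cc1OC.[Na+] | intermediate
9 | 4-(diazomethyl)-1,2-dimethoxybenzene | COc1ccc(C=[N+]=[N-])cc1OC | intermediate
10 | (3,4-dimethoxyphenyl)[(1R,2R,3R)-2-({[tert-butyl(dimethyl)silyl]oxy}methyl)-3-(3,4-dimethoxyphenyl)-1-{[tri(propan-2-yl)silyl]oxy}cyclopropyl]methanone | COc1ccc(C(=O)[C@@]2(O[Si](C(C)C)(C(C)C)C(C)C)[C@@H](c3ccc(OC)c(OC)c3)[C@@H]2CO[Si](C)(C)C(C)(C)C)cc1OC | intermediate
11 | formaldehyde (monomer, freshly made from paraformaldehyde) | C=O | starting material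
12 | (3,4-dimethoxyphenyl)[(3S,4S,5R)-4-({[tert-butyl(dimethyl)silyl]oxy}methyl)-5-(3,4-dimethoxyphenyl)-3-{[tri(propan-2-yl)silyl]oxy}oxolan-3-yl]methanone | COc1ccc(C(=O)[C@@]2(O[Si](C(C)C)(C(C)C)C(C)C)CO[C@@H](c3ccc(OC)c(OC)c3)[C@@H]2CO[Si](C)(C)C(C)(C)C)cc1OC | intermediate
13 | (R)-(3,4-dimethoxyphenyl)[(3S,4S,5R)-4-({[tert-butyl(dimethyl)silyl]oxy}methyl)-5-(3,4-dimethoxyphenyl)-3-{[tri(propan-2-yl)silyl]oxy}oxolan-3-yl]methanol | COc1ccc([C@@H](O)[C@@]2(O[Si](C(C)C)(C(C)C)C(C)C)CO[C@@H](c3ccc(OC)c(OC)c3)[C@@H]2CO[Si](C)(C)C(C)(C)C)cc1OC | intermediate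
14 | (R)-(3,4-dimethoxyphenyl)[(3S,4S,5R)-5-(3,4-dimethoxyphenyl)-4-(hydroxymethyl)-3-{[tri(propan-2-yl)silyl]oxy}oxolan-3-yl]methanol | COc1ccc([C@@H](O)[C@@]2(O[Si](C(C)C)(C(C)C)C(C)C)CO[C@@H](c3ccc(OC)c(OC)c3)[C@@H]2CO)cc1OC | intermediate
15 | 4-methylbenzenesulfonate of the primary hydroxyl of 14 | COc1ccc([C@@H](O)[C@@]2(O[Si](C(C)C)(C(C)C)C(C)C)CO[C@@H](c3ccc(OC)c(OC)c3)[C@@H]2COS(=O)(=O)c4ccc(C)cc4)cc1OC | intermediate
16 | (1R,3aS,4R,6aS)-1,4-bis(3,4-dimethoxyphenyl)-3a-{[tri(propan-2-yl)silyl]oxy}tetrahydro-1H,3H-furo[3,4-c]furan | COc1ccc([C@H]2OC[C@H]3[C@H](c4ccc(OC)c(OC)c4)OC[C@]23O[Si](C(C)C)(C(C)C)C(C)C)cc1OC | intermediate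
17 | (1R,3aS,4R,6aS)-1,4-bis(3,4-dimethoxyphenyl)tetrahydro-1H,3H-furo[3,4-c]furan-3a(4H)-ol | COc1ccc([C@H]2OC[C@H]3[C@H](c4ccc(OC)c(OC)c4)OC[C@]23O)cc1OC | target

**Count**

Total steps: 10. Longest linear sequence: 9 steps (steps 1–3 and 5–10); step 4 is a one-step side branch.

**Steps most likely to fail**

1. Step 6 (Proposed new method). The ring-opened zwitterion may close through the enolate oxygen (Cloke–Wilson isomerisation) faster than it captures formaldehyde, formaldehyde may polymerise or hydroxymethylate the electron-rich arenes on the Lewis acid, or the enolate may add to free formaldehyde from the face away from the benzylic centre and erode the C3 configuration.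

2. Step 5. The benzylic sulfonium ylide may add sluggishly to the hindered captodative enone, may attack the carbonyl (epoxide formation), or may select the enone face poorly, so that the diastereomer ratio and the enantiomeric purity at cyclopropane C2 suffer. Fallback, setting out from 5 and 8 and returning at 14: the same cyclopropanation is run with tetrahydrothiophene as achiral sulfide, the racemic 10 is carried through steps 6–8 to racemic 14, and the primary hydroxyl is esterified with (S)-2-methoxy-2-phenylacetic acid (DCC, DMAP, CH2Cl2). The diastereomeric esters are separated, and the wanted ester of 14 with (S)-2-methoxy-2-phenylacetic acid F1 is cleaved with K2CO3/MeOH to give enantiopure 14.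

3. Step 9. Closure of the strained trans-fused ring may be slow enough for intermolecular etherification, E2 loss of the tosylate, or attack of the second equivalent of base at sulfur to compete. Fallback, setting out from 12 and returning at 16: reductive etherification of 12 itself (Et3SiH, BiBr3 cat., MeCN, 0 °C), in which the silyl ether oxygen adds to the activated aryl ketone and the aryl-stabilised cyclic oxocarbenium ion is reduced by the silane. This forms the other C–O bond of ring A (O5–C4), and hydride delivery anti to the OTIPS group should set C4 with the aryl group syn to it; no new compound is made on this way (F0).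

**Further compounds**

F1 | step 5 | ester of the primary hydroxyl of 14 with (S)-2-methoxy-2-phenylacetic acid | COc1ccc([C@@H](O)[C@@]2(O[Si](C(C)C)(C(C)C)C(C)C)CO[C@@H](c3ccc(OC)c(OC)c3)[C@@H]2COC(=O)[C@@H](OC)c4ccccc4)cc1OC
F0 | step 9 | none | none
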